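Start from the gamma and theta runs, which differ in free base: by 12.0 min gamma has reacted 49.3% of its electrophile and theta 64.9%, so look for the concentration that sets the order of the rate, namely nucleophile, and keep books on free base, the candidate limiting reagent.

| flask | electrophile | free base | protonated nucleophile | remark | time |
|---|---|---|---|---|---|
| gamma | 0.031 M | 0.033 M | 0.0326 M | run made earlier |  |
| theta | 0.031 M | 0.058 M | 0.0326 M | run made earlier |  |
| noon | 0.031 M | 0.0460 M | 0.0326 M |  | 25 min |
| midnight | 0.031 M | 0.0930 M | 0.0326 M |  | 25 min |

- gamma (time / min: electrophile / %, target / %): 1.00: 88.6, 11.7; 2.50: 79.2, 21.6; 5.00: 64.5, 30.8; 12.0: 50.7, 32.2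
- theta (time / min: electrophile / %, target / %): 1.00: 88.0, 12.4; 2.50: 74.7, 23.5; 5.00: 58.9, 35.5; 12.0: 35.1, 42.8

(readings scatter by 1 percentage point)

- acid set free is meant together with its idle adduct
- candidate steps: electrophile + nucleophile -> acid set free + target; nucleophile + acid set free <-> protonated nucleophile; acid set free + free base <-> idle adduct; target -> over-reaction product; acid set free + free base <-> salt of the base

- part of the electrophile that has reacted at the end, noon
- part of the electrophile that has reacted at the end, midnight
- what raising the concentration of free base from its lowest to its highest value here does to the part of the electrophile that has reacted (changes below 5 percentage points count as none) (no change / it falls / it rises)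

Book the free base charge c_K in entries, with c_E the electrophile charge and c_P the protonated nucleophile charge. In the first entry, let c_P of base pull acid set free off the protonated nucleophile, making it salt of the base and leaving nucleophile close to c_E; the rate, a constant times electrophile times nucleophile, is then second order, and the ratio of reacted to unreacted electrophile grows linearly at a rate κ. Read κ from theta, whose remaining base covers its last reading: κ = 0.154 /min.

In the second entry, let c_K − c_P take the acid of each electrophile reacted, which pays in midnight for 195% of the electrophile, so take κ through to 25 min and reckon 79.4%. In noon it pays for 43.2%, which I reckon is reached near 4.94 min.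

In the third entry, each further electrophile costs a second nucleophile to the acid, so with acid counted as bound the books close at the base ceiling C = c_K/(2c_E), which is 74.2% for noon and 53.2% for gamma. The ratio of unreacted electrophile to the gap below C grows exponentially at 0.0795 /min, which puts noon at 71.0% by my reckoning, below midnight.

The forecast says 70% for noon, against my 71.0%, and 80% for midnight, against my 79.4%, and it rises, on the ground that “Once the base runs out, the acid re-protonates the nucleophile, so conversion stalls.”

The flask gives 70.8% for noon and 79.5% for midnight; with more base it rises, by 8.6 percentage points.

    electrophile + nucleophile → acid set free + target (k = 0.0730 /M/s)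
    nucleophile + acid set free ⇌ protonated nucleophile, settled at all times (K = 1300 /M)
    acid set free + free base ⇌ idle adduct, settled at all times (K = 5900 /M)
    target → over-reaction product (k = 8.40 × 10⁻⁴ /s)
    acid set free + free base ⇌ salt of the base, settled at all times (K = 2.20 × 10⁵ /M)

At 25 min noon stands below its reckoned ceiling of 74.2%, with 0.28% of its free base unbound. Take the neighbouring flask, midnight with 0.037 M of free base: its ceiling is 59.7%, its spare base pays for 14.2%, and the same closing gives 58.6% at 25 min. That flask gives 61.4%, above its reckoned ceiling, with 0.13% of its free base unbound and acid set free, which the ceiling counts as bound, standing at 0.00352 M.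

The readings are calculated on assumed constants; noise was put on by code.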